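**Retrosynthetic overview**
1. The 4,5-epoxide comes last, by outer-face epoxidation of the (E)-C4=C5 alkene; the C8 angelate and C13 acetate come from acylation of a macrocyclic diol.
2. The ten-membered carbocycle and the butenolide close together: a C7 (Z)-enol triflate adds to the C6 enal (CrCl2/NiCl2) and the new alkoxide lactonises.
3. Key bond C2–C3: Claisen rearrangement of the allyl vinyl ether made from an ester that joins the acid half (C1, C7–C10) to the allylic alcohol half (C3–C6); it also sets the (E)-C4=C5 alkene.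
4. C8 is bought in (S)-5-(hydroxymethyl)butyrolactone (from L-glutamic acid) and directs the C10 methylation; C11–C13 come from a 3-silyloxypropanoate aldol.
5. Ring order: no ring until step 13 (carbocycle and lactone in one operation), oxirane in step 16.

Assumption: the target is taken as drawn, (4R,5R,6S,8S,10R) with a (Z)-2-methylbut-2-enoate (angelate) at C8; germacrane numbering is used (C1 ketone, C4–C5 epoxide, C6 lactone CH–O, C7=C11, C8 ester carbinol, C10 CH–CH3, C12 lactone C=O, C13 CH2OAc); alcohol 3 is used as the racemate and the transient stereocentres of 10, 17 and 18 are carried as mixtures because later steps erase them.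

Step 1
Reactants: 1 2,2-dimethoxyacetaldehyde (anhydrous); 2 isopropenylmagnesium bromide
Product: 3 rac-1,1-dimethoxy-3-methylbut-3-en-2-ol
Conditions: THF, −78 to 0 °C; then H2O
Reagents that add atoms: none
Why: Grignard 1,2-addition to the aldehyde gives the 2-methylallylic alcohol (C3–C6 unit); the racemate suffices because this carbinol centre is erased in the Claisen rearrangement of step 6.

Step 2
Reactants: 4 (S)-5-(hydroxymethyl)dihydrofuran-2(3H)-one
Product: 5 (S)-5-{[(tert-butyldimethylsilyl)oxy]methyl}dihydrofuran-2(3H)-one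
Conditions: TBSCl, imidazole, CH2Cl2, rt
Reagents that add atoms: tert-butyldimethylsilyl chloride, CC(C)(C)[Si](C)(C)Cl
Why: Routine silylation of the primary alcohol (future C7) leaves the bought stereocentre (future C8) untouched.

Step 3
Reactants: 5 (S)-5-{[(tert-butyldimethylsilyl)oxy]methyl}dihydrofuran-2(3H)-one
Product: 6 (3R,5S)-5-{[(tert-butyldimethylsilyl)oxy]methyl}-3-methyldihydrofuran-2(3H)-one
Conditions: LiN(iPr)2, THF, −78 °C; then MeI, −78 to −40 °C
Reagents that add atoms: iodomethane, CI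
Why: Lactone enolate alkylation in which MeI enters anti to the C5 silyloxymethyl group, giving the trans (3R,5S) lactone and so setting the future C10 from the bought C8 centre.

Step 4
Reactants: 6 (3R,5S)-5-{[(tert-butyldimethylsilyl)oxy]methyl}-3-methyldihydrofuran-2(3H)-one
Product: 9 (2R,4S)-4,5-bis[(tert-butyldimethylsilyl)oxy]-2-methylpentanoic acid, via lithium hydroxy carboxylate 7 (not isolated), via silyl ester 8 (not isolated)
Conditions: LiOH, THF/H2O, rt; evaporate; TBSCl (2.5 equiv), imidazole, DMF, rt; then THF/MeOH/aq. citric acid (pH 4), rt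
Reagents that add atoms: lithium hydroxide, [Li+].[OH-]; tert-butyldimethylsilyl chloride, CC(C)(C)[Si](C)(C)Cl
Why: Saponification, silylation of the freed secondary hydroxyl and the carboxylate, then selective hydrolysis of the labile silyl ester gives the open-chain acid without touching either stereocentre.

Step 5
Reactants: 9 (2R,4S)-4,5-bis[(tert-butyldimethylsilyl)oxy]-2-methylpentanoic acid; 3 rac-1,1-dimethoxy-3-methylbut-3-en-2-ol
Product: 10 1,1-dimethoxy-3-methylbut-3-en-2-yl (2R,4S)-4,5-bis[(tert-butyldimethylsilyl)oxy]-2-methylpentanoate (1:1 epimers at the allylic carbinol carbon)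
Conditions: DCC, DMAP (cat.), CH2Cl2, 0 °C to rt
Reagents that add atoms: none
Why: Steglich esterification joins the two halves through the C1–O–C5 ester that the rearrangement needs; the epimer mixture at C5 is inconsequential.

Step 6
Reactants: 10 1,1-dimethoxy-3-methylbut-3-en-2-yl (2R,4S)-4,5-bis[(tert-butyldimethylsilyl)oxy]-2-methylpentanoate
Product: 12 (2E,7R,9S)-9,10-bis[(tert-butyldimethylsilyl)oxy]-1,1-dimethoxy-3,7-dimethyldec-2-en-6-one, via allyl vinyl ether 11 (not isolated)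
Conditions: Cp2TiMe2 (2.5 equiv), toluene, 70 °C, dark; filtration through basic Al2O3; then toluene, 130 °C
Reagents that add atoms: dimethyltitanocene Cp2TiMe2, C[Ti](C)(C1C=CC=C1)C1C=CC=C1
Why: Petasis methylenation of the only carbonyl gives the 2-substituted allyl vinyl ether, whose Claisen [3,3] rearrangement through a chair with the acetal-bearing substituent equatorial forms the C2–C3 bond, the C1 ketone and the (E)-C4=C5 alkene, erasing the C5 centre and leaving C10 and C8 intact.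

Step 7
Reactants: 12 (2E,7R,9S)-9,10-bis[(tert-butyldimethylsilyl)oxy]-1,1-dimethoxy-3,7-dimethyldec-2-en-6-one
Product: 13 (2E,7R,9S)-9-[(tert-butyldimethylsilyl)oxy]-10-hydroxy-1,1-dimethoxy-3,7-dimethyldec-2-en-6-one
Conditions: HF·pyridine, pyridine, THF, 0 °C
Reagents that add atoms: none
Why: Buffered fluoride cleaves the primary silyl ether much faster than the secondary one and spares the acetal, freeing C7–OH.

Step 8
Reactants: 13 (2E,7R,9S)-9-[(tert-butyldimethylsilyl)oxy]-10-hydroxy-1,1-dimethoxy-3,7-dimethyldec-2-en-6-one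
Product: 14 (2S,4R,8E)-2-[(tert-butyldimethylsilyl)oxy]-10,10-dimethoxy-4,8-dimethyl-5-oxodec-8-enal
Conditions: Dess–Martin periodinane, pyridine, CH2Cl2, 0 °C to rt
Reagents that add atoms: none
Why: Dess–Martin oxidation gives the α-silyloxy aldehyde (C7) under buffered, non-epimerising conditions.

Step 9
Reactants: 14 (2S,4R,8E)-2-[(tert-butyldimethylsilyl)oxy]-10,10-dimethoxy-4,8-dimethyl-5-oxodec-8-enal; 15 methyl 3-[(tert-butyldimethylsilyl)oxy]propanoate
Product: 17 methyl (4S,6R,10E)-4-[(tert-butyldimethylsilyl)oxy]-2-{[(tert-butyldimethylsilyl)oxy]methyl}-3-hydroxy-12,12-dimethoxy-6,10-dimethyl-7-oxododec-10-enoate (mixture at C2 and C3), via lithium ester enolate 16 (not isolated)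
Conditions: 15, LiN(iPr)2, THF, −78 °C; then 14, −78 °C, 20 min; AcOH
Reagents that add atoms: none
Why: Aldol addition of the ester enolate to the aldehyde, which is far more electrophilic than the hindered C1 ketone at −78 °C, brings in C11–C13; the two new centres are erased in steps 10 and 11.

Step 10
Reactants: 17 methyl (4S,6R,10E)-4-[(tert-butyldimethylsilyl)oxy]-2-{[(tert-butyldimethylsilyl)oxy]methyl}-3-hydroxy-12,12-dimethoxy-6,10-dimethyl-7-oxododec-10-enoate
Product: 18 methyl (4S,6R,10E)-4-[(tert-butyldimethylsilyl)oxy]-2-{[(tert-butyldimethylsilyl)oxy]methyl}-12,12-dimethoxy-6,10-dimethyl-3,7-dioxododec-10-enoate (C2 epimers, partly enolised)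
Conditions: Dess–Martin periodinane, pyridine, CH2Cl2, rt
Reagents that add atoms: none
Why: Dess–Martin oxidation of the β-hydroxy ester gives the β-keto ester; it enolises towards the ester, so C8 is not endangered.

Step 11
Reactants: 18 methyl (4S,6R,10E)-4-[(tert-butyldimethylsilyl)oxy]-2-{[(tert-butyldimethylsilyl)oxy]methyl}-12,12-dimethoxy-6,10-dimethyl-3,7-dioxododec-10-enoate
Product: 19 methyl (2Z,4S,6R,10E)-4-[(tert-butyldimethylsilyl)oxy]-2-{[(tert-butyldimethylsilyl)oxy]methyl}-12,12-dimethoxy-6,10-dimethyl-7-oxo-3-[(trifluoromethanesulfonyl)oxy]dodeca-2,10-dienoate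
Conditions: NaH, Et2O, 0 °C; then Tf2O, −78 to 0 °C
Reagents that add atoms: trifluoromethanesulfonic anhydride, O=S(=O)(OS(=O)(=O)C(F)(F)F)C(F)(F)F
Why: Only the β-keto ester is deprotonated, and O-triflation of its sodium-chelated enolate gives the (Z)-enol triflate with triflate cis to the ester, the geometry needed for lactonisation after coupling.

Step 12
Reactants: 19 methyl (2Z,4S,6R,10E)-4-[(tert-butyldimethylsilyl)oxy]-2-{[(tert-butyldimethylsilyl)oxy]methyl}-12,12-dimethoxy-6,10-dimethyl-7-oxo-3-[(trifluoromethanesulfonyl)oxy]dodeca-2,10-dienoate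
Product: 20 methyl (2Z,4S,6R,10E)-4-hydroxy-2-(hydroxymethyl)-6,10-dimethyl-7,12-dioxo-3-[(trifluoromethanesulfonyl)oxy]dodeca-2,10-dienoate
Conditions: 48% aq. HF, MeCN, 0 °C to rt
Reagents that add atoms: water, O
Why: One acidic operation cleaves both silyl ethers and hydrolyses the allylic dimethyl acetal to the (E)-enal while the electron-poor vinyl triflate is inert, exposing the C6 aldehyde and the C8 hydroxyl that directs the ring closure.

Step 13
Reactants: 20 methyl (2Z,4S,6R,10E)-4-hydroxy-2-(hydroxymethyl)-6,10-dimethyl-7,12-dioxo-3-[(trifluoromethanesulfonyl)oxy]dodeca-2,10-dienoate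
Product: 22 (4E,6R,8S,10R)-8,13-dihydroxy-1-oxogermacra-4,7(11)-dien-12,6-olide, via ring-closed hydroxy ester 21 (not isolated)
Conditions: CrCl2 (10 equiv), NiCl2 (5 mol %), DMF, 0.002 M, rt; aqueous work-up
Reagents that add atoms: none
Why: Nozaki–Hiyama–Kishi coupling in which zerovalent nickel inserts into the C7–OTf bond and the vinyl group passes to trivalent chromium and adds to the C6 aldehyde at high dilution, closing the ten-membered ring; C6 is expected cis to the C8 hydroxyl (6R here) through a chromium chelate bridging C8–OH and the aldehyde oxygen on one ring face, and the (Z)-geometry lets the new alkoxide lactonise to the butenolide.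

Step 14
Reactants: 22 (4E,6R,8S,10R)-8,13-dihydroxy-1-oxogermacra-4,7(11)-dien-12,6-olide
Product: 23 (4E,6R,8S,10R)-13-acetoxy-8-hydroxy-1-oxogermacra-4,7(11)-dien-12,6-olide
Conditions: AcCl (1.1 equiv), 2,4,6-collidine, CH2Cl2, −78 °C
Reagents that add atoms: acetyl chloride, CC(Cl)=O
Why: Kinetically selective acylation of the unhindered primary allylic C13–OH over the hindered secondary C8–OH with a weak, non-epimerising base.

Step 15
Reactants: 23 (4E,6R,8S,10R)-13-acetoxy-8-hydroxy-1-oxogermacra-4,7(11)-dien-12,6-olide; 24 angelic acid, (Z)-2-methylbut-2-enoic acid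
Product: 26 (4E,6R,8S,10R)-13-acetoxy-8-[(Z)-2-methylbut-2-enoyloxy]-1-oxogermacra-4,7(11)-dien-12,6-olide, via mixed anhydride 25 (not isolated)
Conditions: 24, 2,4,6-trichlorobenzoyl chloride, Et3N, toluene, rt; then 23, DMAP (cat.), 40 °C
Reagents that add atoms: none
Why: Yamaguchi esterification through the preformed mixed anhydride acylates C8–OH with retention at carbon and, kept mild with little DMAP, with minimal Z-to-E isomerisation of the angelate.

Step 16
Reactants: 26 (4E,6R,8S,10R)-13-acetoxy-8-[(Z)-2-methylbut-2-enoyloxy]-1-oxogermacra-4,7(11)-dien-12,6-olide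
Product: 27 (4R,5R,6S,8S,10R)-13-acetoxy-8-[(Z)-2-methylbut-2-enoyloxy]-4,5-epoxy-1-oxogermacr-7(11)-en-12,6-olide (CNP0229937.2)
Conditions: mCPBA (1.1 equiv), CH2Cl2/aq. pH 8 phosphate buffer, 0 °C
Reagents that add atoms: 3-chloroperbenzoic acid, OOC(=O)c1cccc(Cl)c1
Why: Prilezhaev epoxidation of the only electron-rich alkene from its exposed outer face (C6–H eclipses the alkene to avoid allylic strain with the C4 methyl, so the lactone oxygen lies outside and the ring inside) gives the trans 4R,5R epoxide as in costunolide-type germacranolides; the C6 descriptor changes from R to S only through CIP priorities.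

**Compound list**
1 | 2,2-dimethoxyacetaldehyde | COC(OC)C=O | starting material
2 | isopropenylmagnesium bromide | CC(=C)[Mg]Br | starting material
3 | rac-1,1-dimethoxy-3-methylbut-3-en-2-ol | COC(OC)C(O)C(C)=C | intermediate
4 | (S)-5-(hydroxymethyl)dihydrofuran-2(3H)-one | O=C1CC[C@@H](CO)O1 | starting material
5 | (S)-5-{[(tert-butyldimethylsilyl)oxy]methyl}dihydrofuran-2(3H)-one | O=C1CC[C@@H](CO[Si](C)(C)C(C)(C)C)O1 | intermediate
6 | (3R,5S)-5-{[(tert-butyldimethylsilyl)oxy]methyl}-3-methyldihydrofuran-2(3H)-one | O=C1[C@H](C)C[C@@H](CO[Si](C)(C)C(C)(C)C)O1 | intermediate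
7 | lithium (2R,4S)-5-[(tert-butyldimethylsilyl)oxy]-4-hydroxy-2-methylpentanoate | [Li+].[O-]C(=O)[C@H](C)C[C@@H](CO[Si](C)(C)C(C)(C)C)O | intermediate (not isolated)
8 | tert-butyldimethylsilyl (2R,4S)-4,5-bis[(tert-butyldimethylsilyl)oxy]-2-methylpentanoate | CC(C)(C)[Si](C)(C)OC(=O)[C@H](C)C[C@@H](CO[Si](C)(C)C(C)(C)C)O[Si](C)(C)C(C)(C)C | intermediate (not isolated)
9 | (2R,4S)-4,5-bis[(tert-butyldimethylsilyl)oxy]-2-methylpentanoic acid | OC(=O)[C@H](C)C[C@@H](CO[Si](C)(C)C(C)(C)C)O[Si](C)(C)C(C)(C)C | intermediate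
10 | 1,1-dimethoxy-3-methylbut-3-en-2-yl (2R,4S)-4,5-bis[(tert-butyldimethylsilyl)oxy]-2-methylpentanoate (both epimers at the allylic carbinol carbon) | COC(OC)C(OC(=O)[C@H](C)C[C@@H](CO[Si](C)(C)C(C)(C)C)O[Si](C)(C)C(C)(C)C)C(C)=C | intermediate
11 | 3-{[(3R,5S)-5,6-bis[(tert-butyldimethylsilyl)oxy]-3-methylhex-1-en-2-yl]oxy}-4,4-dimethoxy-2-methylbut-1-ene (allyl vinyl ether) | COC(OC)C(OC(=C)[C@H](C)C[C@@H](CO[Si](C)(C)C(C)(C)C)O[Si](C)(C)C(C)(C)C)C(C)=C | intermediate (not isolated)
12 | (2E,7R,9S)-9,10-bis[(tert-butyldimethylsilyl)oxy]-1,1-dimethoxy-3,7-dimethyldec-2-en-6-one | COC(OC)/C=C(\C)CCC(=O)[C@H](C)C[C@@H](CO[Si](C)(C)C(C)(C)C)O[Si](C)(C)C(C)(C)C | intermediate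
13 | (2E,7R,9S)-9-[(tert-butyldimethylsilyl)oxy]-10-hydroxy-1,1-dimethoxy-3,7-dimethyldec-2-en-6-one | COC(OC)/C=C(\C)CCC(=O)[C@H](C)C[C@@H](CO)O[Si](C)(C)C(C)(C)C | intermediate
14 | (2S,4R,8E)-2-[(tert-butyldimethylsilyl)oxy]-10,10-dimethoxy-4,8-dimethyl-5-oxodec-8-enal | COC(OC)/C=C(\C)CCC(=O)[C@H](C)C[C@@H](C=O)O[Si](C)(C)C(C)(C)C | intermediate
15 | methyl 3-[(tert-butyldimethylsilyl)oxy]propanoate | COC(=O)CCO[Si](C)(C)C(C)(C)C | starting material
16 | lithium 3-[(tert-butyldimethylsilyl)oxy]-1-methoxyprop-1-en-1-olate (lithium enolate of 15) | [Li+].COC([O-])=CCO[Si](C)(C)C(C)(C)C | intermediate (not isolated)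
17 | methyl (4S,6R,10E)-4-[(tert-butyldimethylsilyl)oxy]-2-{[(tert-butyldimethylsilyl)oxy]methyl}-3-hydroxy-12,12-dimethoxy-6,10-dimethyl-7-oxododec-10-enoate (mixture at C2 and C3) | COC(OC)/C=C(\C)CCC(=O)[C@H](C)C[C@@H](C(O)C(CO[Si](C)(C)C(C)(C)C)C(=O)OC)O[Si](C)(C)C(C)(C)C | intermediate
18 | methyl (4S,6R,10E)-4-[(tert-butyldimethylsilyl)oxy]-2-{[(tert-butyldimethylsilyl)oxy]methyl}-12,12-dimethoxy-6,10-dimethyl-3,7-dioxododec-10-enoate (C2 epimers) | COC(OC)/C=C(\C)CCC(=O)[C@H](C)C[C@@H](C(=O)C(CO[Si](C)(C)C(C)(C)C)C(=O)OC)O[Si](C)(C)C(C)(C)C | intermediate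
19 | methyl (2Z,4S,6R,10E)-4-[(tert-butyldimethylsilyl)oxy]-2-{[(tert-butyldimethylsilyl)oxy]methyl}-12,12-dimethoxy-6,10-dimethyl-7-oxo-3-[(trifluoromethanesulfonyl)oxy]dodeca-2,10-dienoate | COC(OC)/C=C(\C)CCC(=O)[C@H](C)C[C@@H](/C(OS(=O)(=O)C(F)(F)F)=C(\CO[Si](C)(C)C(C)(C)C)C(=O)OC)O[Si](C)(C)C(C)(C)C | intermediate
20 | methyl (2Z,4S,6R,10E)-4-hydroxy-2-(hydroxymethyl)-6,10-dimethyl-7,12-dioxo-3-[(trifluoromethanesulfonyl)oxy]dodeca-2,10-dienoate | O=C/C=C(\C)CCC(=O)[C@H](C)C[C@@H](/C(OS(=O)(=O)C(F)(F)F)=C(\CO)C(=O)OC)O | intermediate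
21 | methyl (2Z)-2-[(2R,3E,8R,10S)-2,10-dihydroxy-4,8-dimethyl-7-oxocyclodec-3-en-1-ylidene]-3-hydroxypropanoate | O[C@H]1C[C@@H](C)C(=O)CC/C(C)=C/[C@@H](O)/C1=C(/CO)C(=O)OC | intermediate (not isolated)
22 | (4E,6R,8S,10R)-8,13-dihydroxy-1-oxogermacra-4,7(11)-dien-12,6-olide ((E)-cyclodecenone fused at C6–C7 to a butenolide bearing CH2OH on C11) | O[C@H]1C[C@@H](C)C(=O)CC/C(C)=C/[C@H]2OC(=O)C(CO)=C12 | intermediate
23 | (4E,6R,8S,10R)-13-acetoxy-8-hydroxy-1-oxogermacra-4,7(11)-dien-12,6-olide | O[C@H]1C[C@@H](C)C(=O)CC/C(C)=C/[C@H]2OC(=O)C(COC(C)=O)=C12 | intermediate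
24 | angelic acid, (Z)-2-methylbut-2-enoic acid | C/C=C(/C)C(O)=O | starting material
25 | (Z)-2-methylbut-2-enoic 2,4,6-trichlorobenzoic anhydride | C/C=C(/C)C(=O)OC(=O)c1c(Cl)cc(Cl)cc1Cl | intermediate (not isolated)
26 | (4E,6R,8S,10R)-13-acetoxy-8-[(Z)-2-methylbut-2-enoyloxy]-1-oxogermacra-4,7(11)-dien-12,6-olide | C/C=C(/C)C(=O)O[C@H]1C[C@@H](C)C(=O)CC/C(C)=C/[C@H]2OC(=O)C(COC(C)=O)=C12 | intermediate
27 | (4R,5R,6S,8S,10R)-13-acetoxy-8-[(Z)-2-methylbut-2-enoyloxy]-4,5-epoxy-1-oxogermacr-7(11)-en-12,6-olide (CNP0229937.2) | C/C=C(/C)C(=O)O[C@H]1C[C@@H](C)C(=O)CC[C@@]2(C)O[C@@H]2[C@H]2OC(=O)C(COC(C)=O)=C12 | target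

**Totals and risks**
Total step count: 16 (step 1 is a one-step side branch). Longest linear sequence: 15 steps (4 to 27, steps 2–16).

Step 13 is the most likely to fail: the yield of a ten-membered ring closure at a hindered tetrasubstituted vinyl centre and the C6 configuration both hinge on it, and the chelate model for C6 is a prediction, not a precedent. The fallback sets out from 19 and keeps both silyl ethers through the cyclisation, so that no free hydroxyl is present and the closure is steered by allylic strain around the protected C8 centre instead of a chromium chelate. Oxalic acid on wet silica gel in CH2Cl2 hydrolyses only the acetal to the bis-silyl enal triflate F1; CrCl2/NiCl2 in DMSO/THF at high dilution closes it to the bis-silyl macrolide F2; HF·pyridine in THF then removes both silyl ethers and the route is rejoined at 22.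

Step 11 is second: the enolate of the β-silyloxy β-keto ester can expel silanolate before O-triflation, and the Z geometry is essential. The fallback sets out from 14 and builds C11–C13 with an ether, a far poorer β-leaving group, from a different building block. Aldol addition of the lithium enolate of methyl 3-[(4-methoxybenzyl)oxy]propanoate gives the aldol adduct F3; Dess–Martin oxidation gives the β-keto ester F4; NaH/Tf2O gives the (Z)-enol triflate F5; DDQ in CH2Cl2/pH 7 buffer removes the 4-methoxybenzyl group to give the allylic alcohol F6; aqueous HF in MeCN cleaves the remaining silyl ether and the acetal and the route is rejoined at 20.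

Step 6 is third: methylenation of a hindered α-branched ester may be sluggish, and the titanium reagent must be removed before the product ketone forms. The fallback sets out from 9 and replaces the vinyl ether Claisen by a Carroll rearrangement. DCC/DMAP coupling with Meldrum's acid gives the acyl Meldrum's acid F7; heating F7 with 3 in toluene (acylketene trapping) gives the allyl β-keto ester F8; heating F8 in xylene at 150 °C brings about the [3,3] shift and decarboxylation and the route is rejoined at 12.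

**Further compounds**
F1 | step 13 | methyl (2Z,4S,6R,10E)-4-[(tert-butyldimethylsilyl)oxy]-2-{[(tert-butyldimethylsilyl)oxy]methyl}-6,10-dimethyl-7,12-dioxo-3-[(trifluoromethanesulfonyl)oxy]dodeca-2,10-dienoate | O=C/C=C(\C)CCC(=O)[C@H](C)C[C@@H](/C(OS(=O)(=O)C(F)(F)F)=C(\CO[Si](C)(C)C(C)(C)C)C(=O)OC)O[Si](C)(C)C(C)(C)C
F2 | step 13 | (4E,6R,8S,10R)-8,13-bis[(tert-butyldimethylsilyl)oxy]-1-oxogermacra-4,7(11)-dien-12,6-olide | CC(C)(C)[Si](C)(C)O[C@H]1C[C@@H](C)C(=O)CC/C(C)=C/[C@H]2OC(=O)C(CO[Si](C)(C)C(C)(C)C)=C12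
F3 | step 11 | methyl (4S,6R,10E)-4-[(tert-butyldimethylsilyl)oxy]-3-hydroxy-12,12-dimethoxy-2-{[(4-methoxybenzyl)oxy]methyl}-6,10-dimethyl-7-oxododec-10-enoate | COC(OC)/C=C(\C)CCC(=O)[C@H](C)C[C@@H](C(O)C(COCc1ccc(OC)cc1)C(=O)OC)O[Si](C)(C)C(C)(C)C
F4 | step 11 | methyl (4S,6R,10E)-4-[(tert-butyldimethylsilyl)oxy]-12,12-dimethoxy-2-{[(4-methoxybenzyl)oxy]methyl}-6,10-dimethyl-3,7-dioxododec-10-enoate | COC(OC)/C=C(\C)CCC(=O)[C@H](C)C[C@@H](C(=O)C(COCc1ccc(OC)cc1)C(=O)OC)O[Si](C)(C)C(C)(C)C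
F5 | step 11 | methyl (2Z,4S,6R,10E)-4-[(tert-butyldimethylsilyl)oxy]-12,12-dimethoxy-2-{[(4-methoxybenzyl)oxy]methyl}-6,10-dimethyl-7-oxo-3-[(trifluoromethanesulfonyl)oxy]dodeca-2,10-dienoate | COC(OC)/C=C(\C)CCC(=O)[C@H](C)C[C@@H](/C(OS(=O)(=O)C(F)(F)F)=C(\COCc1ccc(OC)cc1)C(=O)OC)O[Si](C)(C)C(C)(C)C
F6 | step 11 | methyl (2Z,4S,6R,10E)-4-[(tert-butyldimethylsilyl)oxy]-2-(hydroxymethyl)-12,12-dimethoxy-6,10-dimethyl-7-oxo-3-[(trifluoromethanesulfonyl)oxy]dodeca-2,10-dienoate | COC(OC)/C=C(\C)CCC(=O)[C@H](C)C[C@@H](/C(OS(=O)(=O)C(F)(F)F)=C(\CO)C(=O)OC)O[Si](C)(C)C(C)(C)C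
F7 | step 6 | 5-[(2R,4S)-4,5-bis[(tert-butyldimethylsilyl)oxy]-1-hydroxy-2-methylpentylidene]-2,2-dimethyl-1,3-dioxane-4,6-dione | CC1(C)OC(=O)C(=C(O)[C@H](C)C[C@@H](CO[Si](C)(C)C(C)(C)C)O[Si](C)(C)C(C)(C)C)C(=O)O1
F8 | step 6 | 1,1-dimethoxy-3-methylbut-3-en-2-yl (4R,6S)-6,7-bis[(tert-butyldimethylsilyl)oxy]-4-methyl-3-oxoheptanoate | COC(OC)C(OC(=O)CC(=O)[C@H](C)C[C@@H](CO[Si](C)(C)C(C)(C)C)O[Si](C)(C)C(C)(C)C)C(C)=C
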